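**Strategy.** The plan rests on opening the pyranone ring of unit 1 (O1, C2, C3, C4, C4a, C8a) at the C2–C3 bond. C2 is bonded to the ring A oxygen O1 and to a 4-methoxyphenyl ring, so it can be the CH2 of a 4-methoxybenzyl aryl ether, while C3, flanked by the C4 carbonyl, becomes a diazo carbon. A single dirhodium carbenoid C–H insertion then forms C2–C3, closes this ring and sets C2 and C3 cis under neutral conditions. Its precursor is a 2-(4-methoxybenzyloxy)aryl α-diazo ketone whose diazo carbon carries the finished cis (2''R,3''R) flavanone of unit 2, itself made earlier by the same kind of insertion.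

Key step: step 11

Abbreviations: TBS = tert-butyldimethylsilyl, PMB = 4-methoxybenzyl; atoms of unit 2 carry a double prime (C2'', C3'', C4'').

Structure check: the target is (2R,3R,2''R,3''R) with both pyranone rings cis, and the diazo ketone and its insertion product are consistent with it, so no atom or descriptor had to be changed. Alkylating a flavanone enolate would give the trans ring in unit 2, so that ring is also made by carbenoid insertion and meets a strong base only once, at low temperature (step 10).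

Assumption: Rh2(S-PTTL)4 is taken to give the (2R,3R) cis ring in both insertions (steps 9 and 11), which act on nearly identical reacting sites; should step 9 show the opposite sense, Rh2(R-PTTL)4 is used in both.

**Route**

Step 1
Reactants: 1 2',6'-dihydroxy-4'-methoxyacetophenone; 2 4-methoxybenzyl chloride
Product: 3 1-[2-hydroxy-4-methoxy-6-(4-methoxybenzyloxy)phenyl]ethanone
Conditions: K2CO3 (1.2 equiv), 2 (1.05 equiv), acetone, reflux
Reagents that add atoms: none
Why: Williamson ether synthesis; after one of the two equivalent chelated phenols is alkylated, the other is held in a stronger hydrogen bond to the ketone and is much less nucleophilic, so one equivalent of 2 should stop at the mono ether.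

Step 2
Reactants: 3 1-[2-hydroxy-4-methoxy-6-(4-methoxybenzyloxy)phenyl]ethanone
Product: 4 1-[2-(TBSO)-4-methoxy-6-(PMBO)phenyl]ethanone
Conditions: TBSCl, imidazole, DMF, rt to 40 °C
Reagents that add atoms: tert-butyldimethylsilyl chloride, CC(C)(C)[Si](C)(C)Cl
Why: Imidazole-promoted silyl ether formation at the remaining chelated phenol under non-aqueous conditions that leave the benzyl ether untouched.

Step 3
Reactants: 5 2',4',6'-trihydroxyacetophenone
Product: 6 1-[2,4-bis(TBSO)-6-hydroxyphenyl]ethanone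
Conditions: TBSCl (2.1 equiv), imidazole, DMF, 0 °C to rt
Reagents that add atoms: tert-butyldimethylsilyl chloride, CC(C)(C)[Si](C)(C)Cl
Why: Silyl ether formation; the free 4-hydroxyl and one chelated 2-hydroxyl react, after which the last phenol is locked in a hydrogen bond to the carbonyl and should resist a third silylation.

Step 4
Reactants: 6 1-[2,4-bis(TBSO)-6-hydroxyphenyl]ethanone; 7 4-methoxybenzyl alcohol
Product: 8 1-[2,4-bis(TBSO)-6-(PMBO)phenyl]ethanone
Conditions: PPh3, DIAD, THF, 0 °C to rt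
Reagents that add atoms: none
Why: Mitsunobu etherification of the acidic chelated phenol with a primary benzylic alcohol, chosen because it is neutral and cannot cleave or shift the aryl silyl ethers as a carbonate base might.

Step 5
Reactants: 8 1-[2,4-bis(TBSO)-6-(PMBO)phenyl]ethanone
Product: 10 2-bromo-1-[2,4-bis(TBSO)-6-(PMBO)phenyl]ethanone, via trimethylsilyl enol ether 9 (not isolated)
Conditions: Me3SiCl, LiN(SiMe3)2, THF, −78 °C (in situ trapping); then NBS, −78 to 0 °C
Reagents that add atoms: chlorotrimethylsilane, C[Si](C)(C)Cl (atoms kept in 9 only); N-bromosuccinimide, O=C1CCC(=O)N1Br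
Why: α-Bromination through a silyl enol ether; the enol ether is far more nucleophilic toward NBS than the electron-rich arene, and trapping the enolate as it forms leaves the ortho silyl ether no time to migrate.

Step 6
Reactants: 4 1-[2-(TBSO)-4-methoxy-6-(PMBO)phenyl]ethanone
Product: 11 1-[2-(TBSO)-4-methoxy-6-(PMBO)phenyl]butane-1,3-dione
Conditions: LiN(SiMe3)2 (2.2 equiv), THF, −78 °C; 1-acetylbenzotriazole, −78 to −40 °C; aq NH4Cl
Reagents that add atoms: 1-acetylbenzotriazole, CC(=O)n1nnc2ccccc12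
Why: Crossed Claisen-type C-acylation of the lithium enolate with an N-acylbenzotriazole; the second equivalent of base is taken up by the more acidic 1,3-diketone, and no alkoxide is released that could cleave the aryl silyl ether.

Step 7
Reactants: 11 1-[2-(TBSO)-4-methoxy-6-(PMBO)phenyl]butane-1,3-dione; 10 2-bromo-1-[2,4-bis(TBSO)-6-(PMBO)phenyl]ethanone
Product: 12 2-acetyl-4-[2,4-bis(TBSO)-6-(PMBO)phenyl]-1-[2-(TBSO)-4-methoxy-6-(PMBO)phenyl]butane-1,4-dione (racemic)
Conditions: NaH (1.0 equiv), THF, 0 °C; then 10, Bu4NI (cat.), 0 °C to rt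
Reagents that add atoms: none
Why: SN2 C-alkylation of a 1,3-diketone enolate by an α-bromo ketone whose carbonyl is shielded by two ortho substituents against Darzens- or Feist–Benary-type attack; the acetyl group marks the carbon that is to become C3'', and the racemic centre disappears in step 8.

Step 8
Reactants: 12 2-acetyl-4-[2,4-bis(TBSO)-6-(PMBO)phenyl]-1-[2-(TBSO)-4-methoxy-6-(PMBO)phenyl]butane-1,4-dione
Product: 13 4-[2,4-bis(TBSO)-6-(PMBO)phenyl]-2-diazo-1-[2-(TBSO)-4-methoxy-6-(PMBO)phenyl]butane-1,4-dione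
Conditions: 4-acetamidobenzenesulfonyl azide, DBU, MeCN, 0 °C
Reagents that add atoms: 4-acetamidobenzenesulfonyl azide, CC(=O)Nc1ccc(cc1)S(=O)(=O)N=[N+]=[N-]
Why: Deacylative diazo transfer; the diketone enolate attacks the azide and the unhindered acetyl group is cleaved in preference to the twisted, electron-rich aroyl group, so the diazo group lands only next to the unit 2 ketone, which a direct transfer to the plain 1,4-diketone could not ensure.

Step 9
Reactants: 13 4-[2,4-bis(TBSO)-6-(PMBO)phenyl]-2-diazo-1-[2-(TBSO)-4-methoxy-6-(PMBO)phenyl]butane-1,4-dione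
Product: 14 (2R,3R)-3-{2-[2,4-bis(TBSO)-6-(PMBO)phenyl]-2-oxoethyl}-5-(TBSO)-7-methoxy-2-(4-methoxyphenyl)chroman-4-one (2,3-cis)
Conditions: Rh2(S-PTTL)4, dirhodium tetrakis[N-phthaloyl-(S)-tert-leucinate] (1 mol %), CH2Cl2, −40 to 0 °C, slow addition of 13
Reagents that add atoms: none
Why: Dirhodium carbenoid 1,6-C–H insertion of a 2-alkoxyaryl α-diazo ketone, the known entry to cis-2,3-disubstituted chroman-4-ones; the carbenoid inserts into the ether C–H activated by oxygen and the 4-methoxyphenyl ring, the cis relation of C2'' and C3'' follows from the kinetically controlled transition state and their absolute sense from the chiral carboxylate ligands, while the acyl group on the neighbouring CH2 slows the competing 1,2-hydride shift.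

Step 10
Reactants: 14 (2R,3R)-3-{2-[2,4-bis(TBSO)-6-(PMBO)phenyl]-2-oxoethyl}-5-(TBSO)-7-methoxy-2-(4-methoxyphenyl)chroman-4-one
Product: 16 1-[2,4-bis(TBSO)-6-(PMBO)phenyl]-2-diazo-2-[(2R,3R)-5-(TBSO)-7-methoxy-2-(4-methoxyphenyl)-4-oxochroman-3-yl]ethanone, via trifluoroacetyl ketone 15 (not isolated)
Conditions: LiN(SiMe3)2 (1.05 equiv), THF, −78 °C; CF3CO2CH2CF3, −78 °C; aq NH4Cl; then 4-acetamidobenzenesulfonyl azide, Et3N, H2O, MeCN, 0 °C to rt
Reagents that add atoms: 2,2,2-trifluoroethyl trifluoroacetate, O=C(OCC(F)(F)F)C(F)(F)F (atoms kept in 15 only); 4-acetamidobenzenesulfonyl azide, CC(=O)Nc1ccc(cc1)S(=O)(=O)N=[N+]=[N-]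
Why: Detrifluoroacetylative diazo transfer; the hindered amide base at −78 °C should take a proton from the side-chain CH2 faster than the tertiary C3''–H (which in the cis ring lies near the plane of the C4'' carbonyl and is poorly aligned), the enolate is trapped at once as the trifluoroacetyl ketone, and the azide then exchanges that group for N2 while the amine is buffered by the acidic diketone and sulfonamide.

Step 11
Reactants: 16 1-[2,4-bis(TBSO)-6-(PMBO)phenyl]-2-diazo-2-[(2R,3R)-5-(TBSO)-7-methoxy-2-(4-methoxyphenyl)-4-oxochroman-3-yl]ethanone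
Product: 17 (2R,3R)-5,7-bis(TBSO)-3-[(2R,3R)-5-(TBSO)-7-methoxy-2-(4-methoxyphenyl)-4-oxochroman-3-yl]-2-(4-methoxyphenyl)chroman-4-one
Conditions: Rh2(S-PTTL)4 (2 mol %), CH2Cl2, −40 to 0 °C, slow addition of 16
Reagents that add atoms: none
Why: The divalent rhodium catalyst adds to the diazo carbon C3 and expels N2, and the electrophilic carbenoid inserts into one C–H bond of the ArO–CH2–Ar' group through a three-centre transition state with hydride-transfer character, forming C2–C3 and releasing the catalyst. The closest known reaction is the dirhodium carboxylate catalysed insertion of 2-alkoxyaryl α-diazo ketones that gives cis-2,3-disubstituted chroman-4-ones, already used in step 9. The pyranone ring of unit 1 closes as a six-membered ring by 1,6-insertion (carbenoid carbon 1, ether oxygen 5, benzylic carbon 6). C2 and C3 arise in the same concerted, kinetically controlled event, in which the anisyl group on C2 and the unit 2 substituent on C3 both turn away from the dirhodium core and so end up cis, while the attacked face of the carbenoid, hence the (2R,3R) sense, is set by the chiral N-phthaloyl-tert-leucinate ligands acting as in step 9 and supported by the resident C2''/C3'' centres. The step needs insertion to outrun the 1,2-hydride shift from C3'' and ylide formation at the ortho ether oxygens, which the substrate secures through a C–H bond activated by both O1 and the 4-methoxyphenyl ring, a migrating hydrogen deactivated by the adjacent C4'' carbonyl, and silyl ethers that offer no other activated C–H bond, helped by the bulky carboxylates and the low temperature. Since the medium is neutral neither cis ring can epimerise, and any enantiomer of 14 carried along ends up as a separable diastereomer.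

Step 12
Reactants: 17 (2R,3R)-5,7-bis(TBSO)-3-[(2R,3R)-5-(TBSO)-7-methoxy-2-(4-methoxyphenyl)-4-oxochroman-3-yl]-2-(4-methoxyphenyl)chroman-4-one
Product: 18 (2R,3R)-5,7-dihydroxy-3-[(2R,3R)-5-hydroxy-7-methoxy-2-(4-methoxyphenyl)-4-oxochroman-3-yl]-2-(4-methoxyphenyl)chroman-4-one
Conditions: HF·pyridine, pyridine, THF, 0 °C to rt; pH 7 work-up
Reagents that add atoms: none
Why: Fluoride-mediated cleavage of the three aryl silyl ethers in a buffered, weakly acidic medium, which avoids the base-induced epimerisation at C3/C3'' and the retro-oxa-Michael ring opening to which cis flavanones are prone; the methyl ethers are inert.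

**Compound list**

1 | 2',6'-dihydroxy-4'-methoxyacetophenone | CC(=O)c1c(O)cc(OC)cc1O | starting material
2 | 4-methoxybenzyl chloride | COc1ccc(CCl)cc1 | starting material
3 | 1-[2-hydroxy-4-methoxy-6-(4-methoxybenzyloxy)phenyl]ethanone | CC(=O)c1c(O)cc(OC)cc1OCc1ccc(OC)cc1 | intermediate
4 | 1-[2-(TBSO)-4-methoxy-6-(PMBO)phenyl]ethanone | CC(=O)c1c(O[Si](C)(C)C(C)(C)C)cc(OC)cc1OCc1ccc(OC)cc1 | intermediate
5 | 2',4',6'-trihydroxyacetophenone | CC(=O)c1c(O)cc(O)cc1O | starting material
6 | 1-[2,4-bis(TBSO)-6-hydroxyphenyl]ethanone | CC(=O)c1c(O)cc(O[Si](C)(C)C(C)(C)C)cc1O[Si](C)(C)C(C)(C)C | intermediate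
7 | 4-methoxybenzyl alcohol | COc1ccc(CO)cc1 | starting material
8 | 1-[2,4-bis(TBSO)-6-(PMBO)phenyl]ethanone | CC(=O)c1c(OCc2ccc(OC)cc2)cc(O[Si](C)(C)C(C)(C)C)cc1O[Si](C)(C)C(C)(C)C | intermediate
9 | trimethylsilyl enol ether of 8, {1-[2,4-bis(TBSO)-6-(PMBO)phenyl]ethenyloxy}trimethylsilane | C=C(O[Si](C)(C)C)c1c(OCc2ccc(OC)cc2)cc(O[Si](C)(C)C(C)(C)C)cc1O[Si](C)(C)C(C)(C)C | intermediate (not isolated)
10 | 2-bromo-1-[2,4-bis(TBSO)-6-(PMBO)phenyl]ethanone | BrCC(=O)c1c(OCc2ccc(OC)cc2)cc(O[Si](C)(C)C(C)(C)C)cc1O[Si](C)(C)C(C)(C)C | intermediate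
11 | 1-[2-(TBSO)-4-methoxy-6-(PMBO)phenyl]butane-1,3-dione | CC(=O)CC(=O)c1c(O[Si](C)(C)C(C)(C)C)cc(OC)cc1OCc1ccc(OC)cc1 | intermediate
12 | 2-acetyl-4-[2,4-bis(TBSO)-6-(PMBO)phenyl]-1-[2-(TBSO)-4-methoxy-6-(PMBO)phenyl]butane-1,4-dione (racemic) | CC(=O)C(CC(=O)c1c(OCc2ccc(OC)cc2)cc(O[Si](C)(C)C(C)(C)C)cc1O[Si](C)(C)C(C)(C)C)C(=O)c1c(O[Si](C)(C)C(C)(C)C)cc(OC)cc1OCc1ccc(OC)cc1 | intermediate
13 | 4-[2,4-bis(TBSO)-6-(PMBO)phenyl]-2-diazo-1-[2-(TBSO)-4-methoxy-6-(PMBO)phenyl]butane-1,4-dione | [N-]=[N+]=C(CC(=O)c1c(OCc2ccc(OC)cc2)cc(O[Si](C)(C)C(C)(C)C)cc1O[Si](C)(C)C(C)(C)C)C(=O)c1c(O[Si](C)(C)C(C)(C)C)cc(OC)cc1OCc1ccc(OC)cc1 | intermediate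
14 | (2R,3R)-3-{2-[2,4-bis(TBSO)-6-(PMBO)phenyl]-2-oxoethyl}-5-(TBSO)-7-methoxy-2-(4-methoxyphenyl)chroman-4-one | COc1ccc(COc3cc(O[Si](C)(C)C(C)(C)C)cc(O[Si](C)(C)C(C)(C)C)c3C(=O)C[C@H]2C(=O)c3c(O[Si](C)(C)C(C)(C)C)cc(OC)cc3O[C@H]2c2ccc(OC)cc2)cc1 | intermediate
15 | 1-[2,4-bis(TBSO)-6-(PMBO)phenyl]-4,4,4-trifluoro-2-[(2R,3R)-5-(TBSO)-7-methoxy-2-(4-methoxyphenyl)-4-oxochroman-3-yl]butane-1,3-dione (mixture at the chain carbon, largely enolised) | COc1ccc(COc3cc(O[Si](C)(C)C(C)(C)C)cc(O[Si](C)(C)C(C)(C)C)c3C(=O)C(C(=O)C(F)(F)F)[C@H]2C(=O)c3c(O[Si](C)(C)C(C)(C)C)cc(OC)cc3O[C@H]2c2ccc(OC)cc2)cc1 | intermediate (not isolated)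
16 | 1-[2,4-bis(TBSO)-6-(PMBO)phenyl]-2-diazo-2-[(2R,3R)-5-(TBSO)-7-methoxy-2-(4-methoxyphenyl)-4-oxochroman-3-yl]ethanone | COc1ccc(COc3cc(O[Si](C)(C)C(C)(C)C)cc(O[Si](C)(C)C(C)(C)C)c3C(=O)C(=[N+]=[N-])[C@H]2C(=O)c3c(O[Si](C)(C)C(C)(C)C)cc(OC)cc3O[C@H]2c2ccc(OC)cc2)cc1 | intermediate
17 | (2R,3R)-5,7-bis(TBSO)-3-[(2R,3R)-5-(TBSO)-7-methoxy-2-(4-methoxyphenyl)-4-oxochroman-3-yl]-2-(4-methoxyphenyl)chroman-4-one | COc1ccc([C@@H]2Oc3cc(O[Si](C)(C)C(C)(C)C)cc(O[Si](C)(C)C(C)(C)C)c3C(=O)[C@@H]2[C@H]2C(=O)c3c(O[Si](C)(C)C(C)(C)C)cc(OC)cc3O[C@H]2c2ccc(OC)cc2)cc1 | intermediate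
18 | (2R,3R)-5,7-dihydroxy-3-[(2R,3R)-5-hydroxy-7-methoxy-2-(4-methoxyphenyl)-4-oxochroman-3-yl]-2-(4-methoxyphenyl)chroman-4-one | COc1ccc([C@@H]2Oc3cc(O)cc(O)c3C(=O)[C@@H]2[C@H]2C(=O)c3c(O)cc(OC)cc3O[C@H]2c2ccc(OC)cc2)cc1 | target

**Total step count:** 12
**Longest linear sequence:** 9 steps (1, 2, 6, 7, 8, 9, 10, 11, 12; the branch through steps 3, 4, 5 is equally long)

**Steps most likely to fail**

1. Step 11. What may go wrong: migration of the C3'' hydrogen to the carbenoid carbon, or capture of the carbenoid by an ortho ether oxygen followed by a 1,2-shift, may outrun insertion; the two faces of the carbenoid may also be told apart poorly. Fallback, setting out from 14 and returning at 17: the 4-methoxybenzyl ether of 14 is cleaved oxidatively (DDQ, CH2Cl2, pH 7 buffer, 0 °C) to the chelated phenol F1. Enolisation of F1 at C3 with (c-C6H11)2BCl and Et3N, a reagent that should leave the methine C3''–H alone, gives the E enol borinate, which adds to 4-methoxybenzaldehyde (COc1ccc(C=O)cc1) through a chair transition state to give the anti aldol F2; this forms the same C2–C3 bond as the insertion. Mitsunobu cyclisation (PPh3, DIAD, THF, 0 °C) then lets the phenol displace the benzylic hydroxyl with inversion, which turns the anti aldol into the cis ring of 17. The face of the enolate that reacts would rest on the neighbouring C3'' centre alone.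

2. Step 10. What may go wrong: deprotonation at C3'' competing with that at the side-chain CH2, which would epimerise the cis ring of unit 2 or open it by loss of the aryloxide. Fallback, setting out from 14 and returning at 16: the ring-fused C4'' ketone of 14 is reduced selectively (NaBH4, CeCl3·7H2O, MeOH/THF, −40 °C; the other ketone is shielded by two ortho substituents) to the flavan-4-ol F3, the configuration at C4'' being immaterial. Silylation (Et3SiCl, imidazole, DMF) gives the triethylsilyl ether F4, in which C3'' is no longer α to a carbonyl. The diazo transfer sequence of step 10 then gives, by way of the trifluoroacetyl ketone F5, the diazo ketone F6 with only one enolisable position in play. Methanolysis of the alkyl silyl ether (pyridinium p-toluenesulfonate, MeOH, 0 °C, under which aryl silyl ethers and the diazo ketone should persist) gives the diazo alcohol F7, and Dess–Martin periodinane buffered with NaHCO3 restores the C4'' ketone to give 16.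

3. Step 9. What may go wrong: hydride migration from the acyl-substituted CH2 to the carbenoid may compete with insertion, or enantioinduction by the catalyst may be weak. Fallback, setting out from 1 and 10 and returning at 14: monosilylation of 1 (TBSCl, imidazole, CH2Cl2) gives the phenol ketone F8, whose dianion (LiN(SiMe3)2, 2 equiv, THF, −78 °C) is alkylated at carbon by 10 to give the 1,4-diketone F9 with a free phenol. Boron-mediated enolisation ((c-C6H11)2BCl, Et3N), directed to the ketone beside the aryloxyborane, and addition to 4-methoxybenzaldehyde give the racemic anti aldol F10. Mitsunobu closure with inversion (PPh3, DIAD) gives the cis flavanone as a racemate, from which 14 is separated from its enantiomer F11 by chromatography on a chiral stationary phase.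

**Further compounds**

F1 | step 11 | (2R,3R)-3-{2-[2,4-bis(TBSO)-6-hydroxyphenyl]-2-oxoethyl}-5-(TBSO)-7-methoxy-2-(4-methoxyphenyl)chroman-4-one | Oc1cc(O[Si](C)(C)C(C)(C)C)cc(O[Si](C)(C)C(C)(C)C)c1C(=O)C[C@H]1C(=O)c2c(O[Si](C)(C)C(C)(C)C)cc(OC)cc2O[C@H]1c1ccc(OC)cc1
F2 | step 11 | (2R,3S)-1-[2,4-bis(TBSO)-6-hydroxyphenyl]-3-hydroxy-3-(4-methoxyphenyl)-2-[(2R,3R)-5-(TBSO)-7-methoxy-2-(4-methoxyphenyl)-4-oxochroman-3-yl]propan-1-one (anti aldol) | Oc1cc(O[Si](C)(C)C(C)(C)C)cc(O[Si](C)(C)C(C)(C)C)c1C(=O)[C@@H]([C@H](O)c1ccc(OC)cc1)[C@H]1C(=O)c2c(O[Si](C)(C)C(C)(C)C)cc(OC)cc2O[C@H]1c1ccc(OC)cc1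
F3 | step 10 | 4-hydroxy analogue of 14 (flavan-4-ol, ring centres C2'' and C3'' as in 14, C4'' unspecified) | COc1ccc(COc3cc(O[Si](C)(C)C(C)(C)C)cc(O[Si](C)(C)C(C)(C)C)c3C(=O)C[C@H]2C(O)c3c(O[Si](C)(C)C(C)(C)C)cc(OC)cc3O[C@H]2c2ccc(OC)cc2)cc1
F4 | step 10 | triethylsilyl ether of F3 | COc1ccc(COc3cc(O[Si](C)(C)C(C)(C)C)cc(O[Si](C)(C)C(C)(C)C)c3C(=O)C[C@H]2C(O[Si](CC)(CC)CC)c3c(O[Si](C)(C)C(C)(C)C)cc(OC)cc3O[C@H]2c2ccc(OC)cc2)cc1
F5 | step 10 | trifluoroacetyl ketone from F4 (trifluoroacetyl on the side-chain carbon, not isolated) | COc1ccc(COc3cc(O[Si](C)(C)C(C)(C)C)cc(O[Si](C)(C)C(C)(C)C)c3C(=O)C(C(=O)C(F)(F)F)[C@H]2C(O[Si](CC)(CC)CC)c3c(O[Si](C)(C)C(C)(C)C)cc(OC)cc3O[C@H]2c2ccc(OC)cc2)cc1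
F6 | step 10 | diazo ketone with the C4'' triethylsilyl ether | COc1ccc(COc3cc(O[Si](C)(C)C(C)(C)C)cc(O[Si](C)(C)C(C)(C)C)c3C(=O)C(=[N+]=[N-])[C@H]2C(O[Si](CC)(CC)CC)c3c(O[Si](C)(C)C(C)(C)C)cc(OC)cc3O[C@H]2c2ccc(OC)cc2)cc1
F7 | step 10 | diazo ketone with the free C4'' alcohol | COc1ccc(COc3cc(O[Si](C)(C)C(C)(C)C)cc(O[Si](C)(C)C(C)(C)C)c3C(=O)C(=[N+]=[N-])[C@H]2C(O)c3c(O[Si](C)(C)C(C)(C)C)cc(OC)cc3O[C@H]2c2ccc(OC)cc2)cc1
F8 | step 9 | 1-[2-(TBSO)-6-hydroxy-4-methoxyphenyl]ethanone | CC(=O)c1c(O)cc(OC)cc1O[Si](C)(C)C(C)(C)C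
F9 | step 9 | 1-[2,4-bis(TBSO)-6-(PMBO)phenyl]-4-[2-(TBSO)-6-hydroxy-4-methoxyphenyl]butane-1,4-dione | COc1ccc(COc2cc(O[Si](C)(C)C(C)(C)C)cc(O[Si](C)(C)C(C)(C)C)c2C(=O)CCC(=O)c2c(O)cc(OC)cc2O[Si](C)(C)C(C)(C)C)cc1
F10 | step 9 | 4-[2,4-bis(TBSO)-6-(PMBO)phenyl]-2-[hydroxy(4-methoxyphenyl)methyl]-1-[2-(TBSO)-6-hydroxy-4-methoxyphenyl]butane-1,4-dione (anti, racemic; the enantiomer drawn leads to 14) | COc1ccc(COc2cc(O[Si](C)(C)C(C)(C)C)cc(O[Si](C)(C)C(C)(C)C)c2C(=O)C[C@H]([C@H](O)c2ccc(OC)cc2)C(=O)c2c(O)cc(OC)cc2O[Si](C)(C)C(C)(C)C)cc1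
F11 | step 9 | (2S,3S) enantiomer of 14 | COc1ccc(COc3cc(O[Si](C)(C)C(C)(C)C)cc(O[Si](C)(C)C(C)(C)C)c3C(=O)C[C@@H]2C(=O)c3c(O[Si](C)(C)C(C)(C)C)cc(OC)cc3O[C@@H]2c2ccc(OC)cc2)cc1
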